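Substrate is conserved: in the flask, c(substrate) + c(open intermediate) + c(trapped intermediate) + c(uncatalysed product) + c(target) stays at the charge of 1.5 M. The reagent charge of 1.65 M is larger than the substrate charge, and each product uses one reagent per substrate, so substrate is the limiting reagent.

the same everywhere: substrate 1.5 M; reagent 1.65 M; catalyst 9.3 mM
- alder: capture agent 0.15 M; the very flask that is asked about, followed so far
- flask: capture agent 0.150 M; time 20 min

alder run (percent of the substrate charged)

| time / min | uncatalysed product / % | target / % |
|---|---|---|
| 0.833 | 35 | 31 |
| 2.00 | 43 | 48 |
| 4.00 | 36 | 54 |
| 6.00 | 45 | 58 |

(standard deviation of a reading: 2 percentage points)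

- share of uncatalysed product in uncatalysed product plus target at 2.5 s
- share of uncatalysed product in uncatalysed product plus target at 50 s
- share of uncatalysed product in uncatalysed product plus target at 20 min
- which of uncatalysed product and target there is more of at 20 min

- steps thought possible: substrate + reagent -> uncatalysed product; reagent + catalyst + open intermediate -> catalyst + target; open intermediate + capture agent -> trapped intermediate; substrate + catalyst -> catalyst + open intermediate

Substrate leaves by two steps: with reagent to uncatalysed product, or with catalyst to open intermediate. Target and trapped intermediate both come from open intermediate. Both loss rates are proportional to c(substrate), so their ratio goes as c(reagent)/c(catalyst), and the catalyst is returned by each step it takes part in.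

In the alder run, the uncatalysed product readings from 2.00 min on are 43%, 36% and 45%. They show no steady rise, so I take their mean, 41.3%, as the plateau. By the balance, I count the rest of the substrate as opened, which gives an estimate of 0.705 substrate lost directly per substrate opened. I call this the split, a selectivity factor averaged over the run; with the reagent charge held, I take it to go as one over c(catalyst).

As a check, the alder target reading at 6.00 min is 58%, which leaves a gap of 0.67 percentage points against a scatter of 2 points. Neglecting that gap, I expect a share of 41.3% at 20 min, and I expect target to lead, since the split is less than one.

The forecast gives 97% at 2.5 s, 52% at 50 s and 43% at 20 min, with target ahead. It holds that “about 10% of substrate is trapped before target appears”; my gap from the readings is 0.67 points.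

The flask gives shares of 87.8%, 52.6% and 42.3% at the same times, and target leads at 20 min, with 57.3% against 42.0% uncatalysed product.

    substrate + reagent → uncatalysed product (k = 0.0120 M⁻¹ s⁻¹)
    reagent + catalyst + open intermediate → catalyst + target (k = 11.0 M⁻² s⁻¹)
    open intermediate + capture agent → trapped intermediate (k = 0.00420 M⁻¹ s⁻¹)
    substrate + catalyst → catalyst + open intermediate (k = 1.60 M⁻¹ s⁻¹)

With the other concentrations as charged, open intermediate has a half-life of 0.068 min towards target, far shorter than its 18 min towards trapping. My split, read from the alder readings, counts 58.7% of the substrate as opened; the flask holds 57.3% target and 0.649% trapped intermediate at 20 min.

For the neighbour flask with 0.016 M of catalyst, my split scales to an estimated 0.410, which means a share of 29.1% at 20 min. The computed share there is 30.4%.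

(The readings come from a simulation with constants of no real substance; noise was put on by code.)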